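**Plan**

- Retrosynthesis: the MOM ether on the ring C phenol is the only protecting group. The CH2–O aryl ether bond to eugenol (ring D) and the C5–allyl bond are cut next, leaving a trans 2-aryl-3-(hydroxymethyl)-5-chloro-2,3-dihydrobenzofuran. The central cut then removes the C2–aryl bond and the C3–C(carbonyl) bond together.
- Enabling feature: in the dihydrofuran ring B (O1, C2, C3, C3a, C7a) fused to benzene ring A, the guaiacyl ring C sits on C2 next to O1 and the one-carbon arm on the adjacent benzylic C3. Both can therefore be added in one operation across the C2=C3 bond of 5-chloro-7-methoxybenzofuran.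
- Forward: ring B is closed once, as the aromatic furan, from 4-chloro-2-methoxyphenol. The ring C triflate comes from vanillin by MOM protection, Dakin oxidation and triflation. The three-component arylation–methoxycarbonylation joins the halves, followed by epimerisation, reduction, allylation of the chloride, etherification with eugenol and MOM removal.
- Stereochemistry: C2 (S) is set by the chiral bisphosphine in the key step. C3 forms cis by syn addition and is then equilibrated through the ester enolate to trans, which is 3R after reduction. No later step touches either centre.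

Key step: step 6

Assumption: the sense of induction of BINAP is taken to carry over from the arylation of 2,3-dihydrofuran, where the (R)-ligand gives the (R)-configured O–CH(Ar) carbon, so (S)-BINAP is used for 2S; should the benzofuran respond in the opposite sense, (R)-BINAP is used and nothing else changes.

**Route**

Step 1
Reactants: 1 4-chloro-2-methoxyphenol; 2 2-bromo-1,1-diethoxyethane
Product: 3 4-chloro-1-(2,2-diethoxyethoxy)-2-methoxybenzene
Conditions: K2CO3, KI (cat.), DMF, 120 °C
Reagents that add atoms: none
Why: Williamson ether synthesis in which the phenoxide of 1 displaces the primary bromide of 2 by SN2, with iodide as nucleophilic catalyst for the sluggish β-dialkoxy halide.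

Step 2
Reactants: 3 4-chloro-1-(2,2-diethoxyethoxy)-2-methoxybenzene
Product: 5 5-chloro-7-methoxybenzofuran, via 5-chloro-3-ethoxy-7-methoxy-2,3-dihydrobenzofuran 4 (not isolated)
Conditions: polyphosphoric acid, toluene, reflux
Reagents that add atoms: none
Why: Acid-catalysed cyclodehydration of an aryloxyacetaldehyde acetal, in which the oxocarbenium ion undergoes intramolecular Friedel–Crafts alkylation at the only free position ortho to the ether oxygen and 4 then loses ethanol to give the aromatic furan.

Step 3
Reactants: 6 vanillin
Product: 7 3-methoxy-4-(methoxymethoxy)benzaldehyde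
Conditions: MOMCl, iPr2NEt, CH2Cl2, 0 °C to rt
Reagents that add atoms: chloromethyl methyl ether (MOMCl), COCCl
Why: O-alkylation of the phenol gives a MOM acetal that should withstand peracid, triflation, amine and alkoxide bases, hydride and palladium, and still leave under mild acid at the end.

Step 4
Reactants: 7 3-methoxy-4-(methoxymethoxy)benzaldehyde
Product: 9 3-methoxy-4-(methoxymethoxy)phenol, via 3-methoxy-4-(methoxymethoxy)phenyl formate 8 (not isolated)
Conditions: mCPBA, CH2Cl2, rt; then K2CO3 (cat.), MeOH, rt
Reagents that add atoms: 3-chloroperoxybenzoic acid (mCPBA), O=C(OO)c1cccc(Cl)c1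
Why: Dakin-type Baeyer–Villiger oxidation in which the electron-rich aryl group migrates in the Criegee intermediate to give formate 8, which is methanolysed in the same flask to the phenol.

Step 5
Reactants: 9 3-methoxy-4-(methoxymethoxy)phenol
Product: 10 3-methoxy-4-(methoxymethoxy)phenyl trifluoromethanesulfonate
Conditions: Tf2O, pyridine, CH2Cl2, 0 °C
Reagents that add atoms: trifluoromethanesulfonic anhydride (Tf2O), O=S(=O)(OS(=O)(=O)C(F)(F)F)C(F)(F)F
Why: Standard O-sulfonylation of a phenol, with pyridine buffering the triflic acid so that the MOM acetal is kept.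

Step 6
Reactants: 5 5-chloro-7-methoxybenzofuran (3 equiv); 10 3-methoxy-4-(methoxymethoxy)phenyl trifluoromethanesulfonate; 11 carbon monoxide
Product: 12 methyl (2S,3R)-5-chloro-7-methoxy-2-[3-methoxy-4-(methoxymethoxy)phenyl]-2,3-dihydrobenzofuran-3-carboxylate (cis)
Conditions: Pd(OAc)2 (5 mol%), (S)-BINAP (10 mol%), 1,2,2,6,6-pentamethylpiperidine, MeOH (10 equiv), CO/N2 (about 1:9, 1 atm, CO fed slowly), toluene, 70 °C
Reagents that add atoms: methanol, CO
Why: Proposed new method: oxidative addition of triflate 10 to the zerovalent palladium–BINAP complex gives a cationic aryl complex of divalent palladium that should add syn across the C2=C3 bond of 5, aryl to the oxygen-bearing C2 and palladium to benzylic C3, where no syn β-hydrogen exists (C2–H lies anti, C3a is aromatic), so that CO insertion with retention and methanolysis of the acyl complex can release the cis ester and return zerovalent palladium. The closest known reactions are the asymmetric Heck arylation of 2,3-dihydrofuran with aryl triflates and the intramolecular dearomative Heck–carbonylation cascades of indoles and benzofurans, the intermolecular three-component version on a benzofuran being the untested part. No ring is closed in this step. C2 is set by enantioface selection of the bisphosphine, (S)-BINAP being assigned for 2S by analogy with the dihydrofuran case, and C3 follows from the syn carbopalladation and the retentive CO insertion, hence cis. The step needs aryl-to-C2 regioselectivity, secured by the enol-ether polarisation of the furan double bond and the η3-benzyl stabilisation of palladium at C3; it needs chemoselectivity for the triflate over the C5 chloride, secured by the inertness of electron-rich aryl chlorides towards this catalyst at 70 °C; and it needs carbopalladation ahead of direct methoxycarbonylation of the aryl–palladium bond, which the CO-lean atmosphere and the excess of 5 are meant to secure, since the η3-benzyl species has no other fast exit and can wait for CO. The hindered amine only takes up triflic acid and is a poor base for anti elimination of HPd towards the 2-arylbenzofuran.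

Step 7
Reactants: 12 methyl (2S,3R)-5-chloro-7-methoxy-2-[3-methoxy-4-(methoxymethoxy)phenyl]-2,3-dihydrobenzofuran-3-carboxylate
Product: 13 methyl (2S,3S)-5-chloro-7-methoxy-2-[3-methoxy-4-(methoxymethoxy)phenyl]-2,3-dihydrobenzofuran-3-carboxylate (trans)
Conditions: NaOMe (0.3 equiv), MeOH, rt
Reagents that add atoms: none
Why: Epimerisation through the ester enolate relieves the cis-2,3 eclipsing strain and should converge on the trans ester (C3 now S), while C2 should stay untouched because β-elimination of the ring oxygen would be the reverse of a 5-endo-trig closure and is stereoelectronically slow.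

Step 8
Reactants: 13 methyl (2S,3S)-5-chloro-7-methoxy-2-[3-methoxy-4-(methoxymethoxy)phenyl]-2,3-dihydrobenzofuran-3-carboxylate
Product: 14 [(2S,3R)-5-chloro-7-methoxy-2-[3-methoxy-4-(methoxymethoxy)phenyl]-2,3-dihydrobenzofuran-3-yl]methanol (trans)
Conditions: LiAlH4, THF, 0 °C; Fieser work-up
Reagents that add atoms: none
Why: Hydride reduction of the ester to the primary alcohol removes the epimerisable α-hydrogen situation at C3 without touching the aryl chloride, the MOM ether or either stereocentre (the C3 descriptor changes from S to R only because the substituent priorities change).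

Step 9
Reactants: 14 [(2S,3R)-5-chloro-7-methoxy-2-[3-methoxy-4-(methoxymethoxy)phenyl]-2,3-dihydrobenzofuran-3-yl]methanol; 15 allylboronic acid pinacol ester
Product: 16 [(2S,3R)-5-allyl-7-methoxy-2-[3-methoxy-4-(methoxymethoxy)phenyl]-2,3-dihydrobenzofuran-3-yl]methanol
Conditions: Pd(OAc)2 (3 mol%), SPhos (6 mol%), K3PO4, THF/H2O, 70 °C
Reagents that add atoms: none
Why: Suzuki–Miyaura coupling in which the electron-rich biaryl phosphine enables oxidative addition into the unhindered aryl chloride and the allylboronate transmetallates under aqueous phosphate, the free alcohol being tolerated and the eugenol allyl group not yet present to be isomerised by palladium hydrides.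

Step 10
Reactants: 16 [(2S,3R)-5-allyl-7-methoxy-2-[3-methoxy-4-(methoxymethoxy)phenyl]-2,3-dihydrobenzofuran-3-yl]methanol; 17 eugenol
Product: 18 (2S,3R)-5-allyl-3-[(4-allyl-2-methoxyphenoxy)methyl]-7-methoxy-2-[3-methoxy-4-(methoxymethoxy)phenyl]-2,3-dihydrobenzofuran
Conditions: PPh3, DIAD, THF, 0 °C to rt
Reagents that add atoms: none
Why: Mitsunobu etherification in which the primary alcohol is activated as its alkoxyphosphonium ion and displaced by the phenoxide of eugenol (the only free phenol present), the reaction centre being an achiral CH2 so that no stereocentre is involved.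

Step 11
Reactants: 18 (2S,3R)-5-allyl-3-[(4-allyl-2-methoxyphenoxy)methyl]-7-methoxy-2-[3-methoxy-4-(methoxymethoxy)phenyl]-2,3-dihydrobenzofuran
Product: 19 4-[(2S,3R)-5-allyl-3-[(4-allyl-2-methoxyphenoxy)methyl]-7-methoxy-2,3-dihydrobenzofuran-2-yl]-2-methoxyphenol (CNP0138854.1)
Conditions: HCl (cat., methanolic), MeOH/THF, rt to 40 °C
Reagents that add atoms: none
Why: Acid-catalysed acetal exchange cleaves the phenolic MOM ether under conditions mild enough to spare both allyl groups, and any reversible opening of the benzylic C2–O bond would return to the favoured trans ring because C3 is fixed.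

**Compound list**

1 | 4-chloro-2-methoxyphenol | COc1cc(Cl)ccc1O | starting material
2 | 2-bromo-1,1-diethoxyethane (bromoacetaldehyde diethyl acetal) | CCOC(CBr)OCC | starting material
3 | 4-chloro-1-(2,2-diethoxyethoxy)-2-methoxybenzene | CCOC(COc1ccc(Cl)cc1OC)OCC | intermediate
4 | 5-chloro-3-ethoxy-7-methoxy-2,3-dihydrobenzofuran (racemic, not isolated) | CCOC1COc2c(OC)cc(Cl)cc21 | intermediate
5 | 5-chloro-7-methoxybenzofuran | COc1cc(Cl)cc2ccoc12 | intermediate
6 | vanillin | COc1cc(C=O)ccc1O | starting material
7 | 3-methoxy-4-(methoxymethoxy)benzaldehyde | COCOc1ccc(C=O)cc1OC | intermediate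
8 | 3-methoxy-4-(methoxymethoxy)phenyl formate (not isolated) | COCOc1ccc(OC=O)cc1OC | intermediate
9 | 3-methoxy-4-(methoxymethoxy)phenol | COCOc1ccc(O)cc1OC | intermediate
10 | 3-methoxy-4-(methoxymethoxy)phenyl trifluoromethanesulfonate | COCOc1ccc(OS(=O)(=O)C(F)(F)F)cc1OC | intermediate
11 | carbon monoxide | [C-]#[O+] | starting material
12 | methyl (2S,3R)-5-chloro-7-methoxy-2-[3-methoxy-4-(methoxymethoxy)phenyl]-2,3-dihydrobenzofuran-3-carboxylate (cis) | COC(=O)[C@@H]1c2cc(Cl)cc(OC)c2O[C@@H]1c1ccc(OCOC)c(OC)c1 | intermediate
13 | methyl (2S,3S)-5-chloro-7-methoxy-2-[3-methoxy-4-(methoxymethoxy)phenyl]-2,3-dihydrobenzofuran-3-carboxylate (trans) | COC(=O)[C@H]1c2cc(Cl)cc(OC)c2O[C@@H]1c1ccc(OCOC)c(OC)c1 | intermediate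
14 | [(2S,3R)-5-chloro-7-methoxy-2-[3-methoxy-4-(methoxymethoxy)phenyl]-2,3-dihydrobenzofuran-3-yl]methanol (trans) | OC[C@H]1c2cc(Cl)cc(OC)c2O[C@@H]1c1ccc(OCOC)c(OC)c1 | intermediate
15 | allylboronic acid pinacol ester (2-allyl-4,4,5,5-tetramethyl-1,3,2-dioxaborolane) | C=CCB1OC(C)(C)C(C)(C)O1 | starting material
16 | [(2S,3R)-5-allyl-7-methoxy-2-[3-methoxy-4-(methoxymethoxy)phenyl]-2,3-dihydrobenzofuran-3-yl]methanol | OC[C@H]1c2cc(CC=C)cc(OC)c2O[C@@H]1c1ccc(OCOC)c(OC)c1 | intermediate
17 | eugenol (4-allyl-2-methoxyphenol) | C=CCc1ccc(O)c(OC)c1 | starting material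
18 | (2S,3R)-5-allyl-3-[(4-allyl-2-methoxyphenoxy)methyl]-7-methoxy-2-[3-methoxy-4-(methoxymethoxy)phenyl]-2,3-dihydrobenzofuran | C=CCc1ccc(OC[C@H]2c3cc(CC=C)cc(OC)c3O[C@@H]2c2ccc(OCOC)c(OC)c2)c(OC)c1 | intermediate
19 | 4-[(2S,3R)-5-allyl-3-[(4-allyl-2-methoxyphenoxy)methyl]-7-methoxy-2,3-dihydrobenzofuran-2-yl]-2-methoxyphenol | C=CCc1ccc(OC[C@H]2c3cc(CC=C)cc(OC)c3O[C@@H]2c2ccc(O)c(OC)c2)c(OC)c1 | target

**Step count and risks**

Total step count: 11. Longest linear sequence: 9 steps (vanillin 6 to 19 through steps 3, 4, 5, 6, 7, 8, 9, 10, 11); the phenol branch (steps 1 and 2) joins at step 6.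

Steps most likely to fail:

1. Step 6 (proposed new method). The aryl–palladium bond may be carbonylated before it adds to the furan, the C3–palladium species may lose HPd and rearomatise, or the facial selectivity may be poor. The fallback uses known chemistry, sets out from 1 and 7 and returns at 12.
   - Ortho-iodination of 1 with NIS should give 4-chloro-2-iodo-6-methoxyphenol F1.
   - Reduction of 7 with NaBH4 in MeOH should give [3-methoxy-4-(methoxymethoxy)phenyl]methanol F2.
   - Mitsunobu etherification of F1 with F2 (PPh3, DIAD, THF) should give 5-chloro-1-iodo-3-methoxy-2-{[3-methoxy-4-(methoxymethoxy)phenyl]methoxy}benzene F3.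
   - Palladium-catalysed cross-coupling of the aryl iodide with methyl diazoacetate, with retention of the diazo group (Pd(PPh3)4, Et3N, Bu4NBr, MeCN, rt), should give methyl 2-(5-chloro-3-methoxy-2-{[3-methoxy-4-(methoxymethoxy)phenyl]methoxy}phenyl)-2-diazoacetate F4.
   - Enantioselective intramolecular C–H insertion of the rhodium carbenoid into the benzylic OCH2 group is an established cis-selective route to 2-aryl-2,3-dihydrobenzofuran-3-carboxylates. With dirhodium tetrakis[N-phthaloyl-(S)-tert-leucinate], Rh2(S-PTTL)4, or its antipode, whichever gives the 2S series, in toluene at low temperature, it should give 12.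

2. Step 9. Oxidative addition into the electron-rich C–Cl bond may be sluggish, the allylboronate may protodeboronate, or the new double bond may migrate into conjugation. The fallback reverses the polarity, sets out from 14 and returns at 16.
   - Miyaura borylation of the chloride (Pd2(dba)3, XPhos, B2pin2, KOAc, dioxane, 100 °C) should give [(2S,3R)-7-methoxy-2-[3-methoxy-4-(methoxymethoxy)phenyl]-5-(4,4,5,5-tetramethyl-1,3,2-dioxaborolan-2-yl)-2,3-dihydrobenzofuran-3-yl]methanol F5.
   - Coupling of F5 with allyl bromide through a π-allyl complex (Pd(PPh3)4, K2CO3, THF/H2O, 50 °C) should then give 16.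

3. Step 10. The activated alcohol may eliminate towards the exocyclic alkene and aromatise, or the branched alkoxyphosphonium ion may be displaced too slowly. The fallback sets out from 16 and returns at 18.
   - Mesylation (MsCl, Et3N, CH2Cl2, 0 °C) should give the isolable [(2S,3R)-5-allyl-7-methoxy-2-[3-methoxy-4-(methoxymethoxy)phenyl]-2,3-dihydrobenzofuran-3-yl]methyl methanesulfonate F6.
   - Williamson displacement of F6 by the caesium phenoxide of eugenol 17 (Cs2CO3, DMF, 60 °C) should then give 18.

Further compounds

F1 | step 6 | 4-chloro-2-iodo-6-methoxyphenol | COc1cc(Cl)cc(I)c1O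
F2 | step 6 | [3-methoxy-4-(methoxymethoxy)phenyl]methanol | COCOc1ccc(CO)cc1OC
F3 | step 6 | 5-chloro-1-iodo-3-methoxy-2-{[3-methoxy-4-(methoxymethoxy)phenyl]methoxy}benzene | COCOc1ccc(COc2c(I)cc(Cl)cc2OC)cc1OC
F4 | step 6 | methyl 2-(5-chloro-3-methoxy-2-{[3-methoxy-4-(methoxymethoxy)phenyl]methoxy}phenyl)-2-diazoacetate | COC(=O)C(=[N+]=[N-])c1cc(Cl)cc(OC)c1OCc1ccc(OCOC)c(OC)c1
F5 | step 9 | [(2S,3R)-7-methoxy-2-[3-methoxy-4-(methoxymethoxy)phenyl]-5-(4,4,5,5-tetramethyl-1,3,2-dioxaborolan-2-yl)-2,3-dihydrobenzofuran-3-yl]methanol | OC[C@H]1c2cc(B3OC(C)(C)C(C)(C)O3)cc(OC)c2O[C@@H]1c1ccc(OCOC)c(OC)c1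
F6 | step 10 | [(2S,3R)-5-allyl-7-methoxy-2-[3-methoxy-4-(methoxymethoxy)phenyl]-2,3-dihydrobenzofuran-3-yl]methyl methanesulfonate | CS(=O)(=O)OC[C@H]1c2cc(CC=C)cc(OC)c2O[C@@H]1c1ccc(OCOC)c(OC)c1
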